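The pitfall in a slow-starting flask is to read the flat early stretch as a slow reaction and count minutes, when the curves suggest that product breeds product, so the clock to count is doublings.

| flask | starting material | partner | protic impurity | temperature | remark | time |
|---|---|---|---|---|---|---|
| spring | 0.081 M | 1.5 equiv | 0.0162 M | −10 °C | run made earlier |  |
| noon | 0.081 M | 0.75 equiv | 0.0162 M | 5 °C | run made earlier |  |
| autumn | 0.081 M | 3 equiv | 0.0162 M | −10 °C | run made earlier |  |
| winter | 0.16 M | 1.5 equiv | 0.0162 M | 5 °C | run made earlier |  |
| cedar | 0.081 M (fed, over 2.0 min) | 1.50 equiv | 0.0162 M | 5 °C | all else is in the flask from the start; the feed brings no volume worth counting | 2.5 min |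
| birch | 0.081 M | 1.50 equiv (fed, over 2.0 min) | 0.0162 M |  | the addition at −25 °C, then warmed to 5 °C; the feed brings no volume worth counting | 2.5 min |
| oak | 0.081 M | 1.50 equiv (in portions, 4, over 2.0 min) | 0.0162 M | 5 °C | first portion at the start, last at 2.0 min | 2.5 min |
| larch | 0.081 M | 1.50 equiv | 0.0162 M | 5 °C | everything together at the start | 2.5 min |
| ash | 0.081 M | 1.50 equiv | 0.0162 M |  | everything together at the start at −25 °C, warmed to 5 °C at 2.0 min | 2.5 min |



- spring (time / min: product / %, starting material / %): 0.333: 0, 100; 0.833: 5, 95; 1.33: 15, 85; 2.00: 37, 67; 3.00: 59, 42; 4.00: 71, 30; 5.00: 78, 23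
- noon (time / s: product / %, starting material / %): 12.0: 2, 101; 25.0: 3, 97; 40.0: 9, 93; 50.0: 11, 89; 60.0: 13, 88; 80.0: 19, 80; 90.0: 22, 77
- autumn (time / min: product / %, starting material / %): 0.333: 3, 95; 0.500: 8, 90; 0.833: 30, 69; 1.33: 70, 28; 2.00: 91, 10; 3.00: 98, 1
- winter (time / s: product / %, starting material / %): 10.0: 35, 66; 25.0: 84, 12; 40.0: 94, 4; 60.0: 97, 5; 90.0: 100, 2

(standard deviation of a reading: 1.5 percentage points)

- which flask leads in amount of product, in percent of the starting material charged ("all alike" within 1.5 percentage points) (cedar / birch / oak / larch / ash / all alike)
- how much product is there at the end, in percent of the starting material charged: cedar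
- how much product is there at the end, in percent of the starting material charged: birch
- how much product is there at the end, in percent of the starting material charged: oak
- how much product is there at the end, in percent of the starting material charged: larch
- how much product is there at the end, in percent of the starting material charged: ash

The runs rise as an S, so I try this: starting material is lost at k × [starting material] × [partner] × [product]. I take free partner as the charge less the protic impurity and less what product has used. Across the steepest stretch of winter, at 5 °C, this gives k = 9.28 M⁻² s⁻¹.

But one stretch of one run proves little, and my orders may merely suit it. Noon stands at the same temperature with 0.75 equiv of partner against 1.5 equiv, and half the concentration of starting material, and its late stretch gives 10.3 M⁻² s⁻¹. The law survives.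

Early on, with starting material and free partner near their starting values, product then grows exponentially. That gives 8.75 s for τ, the doubling time: the natural logarithm of two over k, starting material and free partner, at 5 °C.

Birch is fed cold, so its warm window is 0.500 min, and that holds 3.43 doublings. Doublings need a seed, though, and I can read none. So I assume a seed the size of the scatter, 1.5 percentage points, and my reckoning for birch is 16.1%. That assumption is the weak point of the reckoning, and no run tests it.

The forecast differs. It puts larch first, with cedar 80%, birch 50%, oak 62%, larch 92% and ash 58%. Of the late flasks it says: “Ash and birch spend two cold minutes doing little”.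

The flasks give cedar 33.8%, birch 23.9%, oak 78.3%, larch 76.3% and ash 29.6%, so oak leads.

    starting material + partner + released group → product + 2 released group (k = 17.0 M⁻² s⁻¹, Ea = 42.0 kJ mol⁻¹)
    starting material + partner → product + released group (k = 0.0120 M⁻¹ s⁻¹, Ea = 68.0 kJ mol⁻¹)
    2 partner → homo dimer (k = 0.0790 M⁻¹ s⁻¹, Ea = 59.0 kJ mol⁻¹)
    partner + protic impurity → quenched reagent (k = 1.90 M⁻¹ s⁻¹, Ea = 53.0 kJ mol⁻¹)
    (constants at 5 °C)

In birch at 2.35 min, the half-life of starting material by the step needing released group is 0.98 min, and the warm window is about half of that. In birch, 76% of the starting material still stands at 2.50 min. Birch's product climbs from 0.404% at 2.00 min to 23.9%, which is 5.89 doublings against my 3.43. Birch's neighbour with 3.80 equiv of partner has τ = 3.16 s, so its window holds 9.49 doublings, more than my seed needs to pass the whole charge, and it ends at 93.6%.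

Readings and results were computed from invented constants, and the scatter is random.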